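1. Rings: A–O–B; B and C are the benzo rings of the dioxin; C and D are those of the furan; D–O–E. Target ⇐ eightfold O-demethylation of its octamethyl ether, in which the ring C OH is already free.
2. Furan ring (closed second) ⇐ loss of water from a fucol-type 2,2'-biphenol. The biphenol is made in the same flask by oxidative C–C phenol cross-coupling of an eckol tetramethyl ether (ring C OH groups free) with a diphlorethol tetramethyl ether (one free OH on ring D).
3. Dioxin ring (closed first) ⇐ intramolecular oxidative C–O phenol coupling of a branched triphlorethol. The central ring B phenol attacks the one neighbouring ring that still carries free OH groups.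
4. Hidden symmetry: the halves A–O–B and E–O–D are the same aryl bromide. Its Br becomes the ring C oxygen in one half and H in the other, and its doubly flanked OMe becomes the ring-closing OH in both.
5. That bromide ⇐ 1,3,5-trimethoxybenzene (dibromination) + 3,5-dimethoxyphenol (Ullmann); ring C ⇐ 3,5-bis(benzyloxy)phenol.

Assumption: the target has no stereocentre and no stable stereoaxis, so it is achiral and there is no configuration to set or resolve.

Step 1
Reactants: 1 1,3,5-trimethoxybenzene
Product: 2 2,4-dibromo-1,3,5-trimethoxybenzene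
Conditions: NBS (2.05 equiv), MeCN, 0 °C → rt
Reagents that add atoms: N-bromosuccinimide, O=C1CCC(=O)N1Br
Why: Electrophilic aromatic bromination of a triply activated arene stops at the 2,4-dibromide with two equivalents of NBS, because each bromine crowds and deactivates the ring; no stereocentre is formed.

Step 2
Reactants: 2 2,4-dibromo-1,3,5-trimethoxybenzene; 3 3,5-dimethoxyphenol
Product: 4 2-bromo-4-(3,5-dimethoxyphenoxy)-1,3,5-trimethoxybenzene
Conditions: 2 (3 equiv), CuI (10 mol %), picolinic acid (20 mol %), K3PO4, DMSO, 110 °C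
Reagents that add atoms: none
Why: Ullmann-type copper-catalysed diaryl ether synthesis with a ligand system made for hindered partners, in which a threefold excess of the symmetric dibromide (recovered) holds the reaction at mono-substitution.

Step 3
Reactants: 4 2-bromo-4-(3,5-dimethoxyphenoxy)-1,3,5-trimethoxybenzene; 5 3,5-bis(benzyloxy)phenol
Product: 6 2-[3,5-bis(benzyloxy)phenoxy]-4-(3,5-dimethoxyphenoxy)-1,3,5-trimethoxybenzene
Conditions: 5 (1.5 equiv), CuI (20 mol %), picolinic acid (40 mol %), K3PO4, DMSO, 115 °C
Reagents that add atoms: none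
Why: A second Ullmann-type ether synthesis joins an unhindered phenoxide to the remaining bromide, and benzyl and methyl ethers are inert to these conditions.

Step 4
Reactants: 6 2-[3,5-bis(benzyloxy)phenoxy]-4-(3,5-dimethoxyphenoxy)-1,3,5-trimethoxybenzene
Product: 7 2-(3,5-dihydroxyphenoxy)-6-(3,5-dimethoxyphenoxy)-3,5-dimethoxyphenol
Conditions: BCl3 (6 equiv), C6HMe5 (6 equiv), CH2Cl2, −78 → 0 °C; then H2O
Reagents that add atoms: none
Why: In this Lewis acid ether cleavage, BCl3 with pentamethylbenzene as benzyl cation trap removes both benzyl groups in the cold and on warming cleaves only the methoxy group flanked on both sides (twisted out of conjugation, so the most basic), the selectivity known from 1,2,3-trimethoxybenzene giving 2,6-dimethoxyphenol.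

Step 5
Reactants: 7 2-(3,5-dihydroxyphenoxy)-6-(3,5-dimethoxyphenoxy)-3,5-dimethoxyphenol
Product: 8 4-(3,5-dimethoxyphenoxy)-1,3-dimethoxydibenzo[b,e][1,4]dioxine-6,8-diol
Conditions: Ag2O (1.05 equiv), acetone/toluene 1:1 (2 mM), Ar, dark, rt
Reagents that add atoms: none
Why: Proposed new method: Ag2O takes one electron from the most electron-rich OH, the central 2,6-bis(aryloxy)phenol of ring B, whose radical cannot dimerise (both ortho carbons are substituted and the para carbon is walled in by two OMe) and can reach only the ortho carbons of its two aryloxy neighbours through a six-membered transition state; it adds to the ring with free OH groups, at a carbon ortho to one OH and para to the other (the positions that couple in phenol oxidation, and both such carbons are equivalent), rather than to O-methylated ring A, then a second electron and a proton are lost and the dienone tautomerises to the dioxin; the closest known type is Barton-type intramolecular oxidative phenolic C–O coupling (griseofulvin-type spirocyclisation, Ag2O-mediated benzodioxane neolignan synthesis, copper/O2 poly(phenylene oxide) coupling); no stereocentre is formed.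

Step 6
Reactants: 4 2-bromo-4-(3,5-dimethoxyphenoxy)-1,3,5-trimethoxybenzene
Product: 9 2-bromo-6-(3,5-dimethoxyphenoxy)-3,5-dimethoxyphenol
Conditions: BCl3 (1.5 equiv), CH2Cl2, −78 → 0 °C; then H2O
Reagents that add atoms: none
Why: This is the same hindrance-selective Lewis acid ether cleavage as in step 4, since only the methoxy group between Br and the aryloxy group is flanked on both sides.

Step 7
Reactants: 9 2-bromo-6-(3,5-dimethoxyphenoxy)-3,5-dimethoxyphenol
Product: 10 2-(3,5-dimethoxyphenoxy)-3,5-dimethoxyphenol
Conditions: H2 (1 atm), Pd/C, NaOAc, MeOH, rt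
Reagents that add atoms: none
Why: Catalytic hydrodehalogenation removes the aryl bromine, and diaryl and methyl ethers are untouched.

Step 8
Reactants: 8 4-(3,5-dimethoxyphenoxy)-1,3-dimethoxydibenzo[b,e][1,4]dioxine-6,8-diol; 10 2-(3,5-dimethoxyphenoxy)-3,5-dimethoxyphenol
Product: 12 octa-O-methylphlorofucofuroeckol A, via biaryl triol 11 (not isolated)
Conditions: 10 (3 equiv), FeCl3 (20 mol %), t-BuOOt-Bu (1.2 equiv), HFIP, rt; then HCl (4 M in dioxane), 50 °C
Reagents that add atoms: none
Why: Proposed new method: ring C of 8 is a para-aryloxyphenol and so the easier partner to oxidise, while 10 is harder to oxidise but the better carbon nucleophile, the pairing that favours cross- over homo-coupling in iron-catalysed oxidative phenol cross-coupling; both partners bind iron through a free OH, so the bond forms ortho to each OH, at C9 of 8 (also para to the 6-OH and next to the weaker, tied-back dioxin oxygen, unlike C7) and at C6 of 10 (C4 is walled in by two OMe), and the fully O-methylated rings A, B and E stay out; 11 forms as a racemic axis that disappears on closure; in the acid stage only ring C still has two free meta OH groups and reacts as its keto tautomer (as in the HCl/MeOH etherification of phloroglucinol, which stops once two oxygens are alkylated), so the single OH of ring D adds to C8 and water leaves, which puts the furan oxygen next to the ring E ether; the closest known types are the iron/peroxide tandem oxidative coupling–annulation of phenols with 1,3-dicarbonyls to benzofurans and the acid cyclodehydration of 2,2'-biphenols to dibenzofurans.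

Step 9
Reactants: 12 octa-O-methylphlorofucofuroeckol A
Product: 13 phlorofucofuroeckol A
Conditions: BBr3 (20 equiv), CH2Cl2, −78 °C → rt; then H2O; Sephadex LH-20
Reagents that add atoms: none
Why: BBr3 aryl methyl ether cleavage removes all eight methyl groups and leaves diaryl ether, dioxin and furan C–O bonds intact; the product is achiral.

Compound list
1 | 1,3,5-trimethoxybenzene | COc1cc(OC)cc(OC)c1 | starting material
2 | 2,4-dibromo-1,3,5-trimethoxybenzene | COc1cc(OC)c(Br)c(OC)c1Br | intermediate
3 | 3,5-dimethoxyphenol | COc1cc(O)cc(OC)c1 | starting material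
4 | 2-bromo-4-(3,5-dimethoxyphenoxy)-1,3,5-trimethoxybenzene | COc1cc(OC)c(Oc2cc(OC)cc(OC)c2)c(OC)c1Br | intermediate
5 | 3,5-bis(benzyloxy)phenol | Oc1cc(OCc2ccccc2)cc(OCc2ccccc2)c1 | starting material
6 | 2-[3,5-bis(benzyloxy)phenoxy]-4-(3,5-dimethoxyphenoxy)-1,3,5-trimethoxybenzene | COc1cc(OC)c(Oc2cc(OC)cc(OC)c2)c(OC)c1Oc1cc(OCc2ccccc2)cc(OCc2ccccc2)c1 | intermediate
7 | 2-(3,5-dihydroxyphenoxy)-6-(3,5-dimethoxyphenoxy)-3,5-dimethoxyphenol | COc1cc(OC)c(Oc2cc(OC)cc(OC)c2)c(O)c1Oc1cc(O)cc(O)c1 | intermediate
8 | 4-(3,5-dimethoxyphenoxy)-1,3-dimethoxydibenzo[b,e][1,4]dioxine-6,8-diol (eckol tetramethyl ether, ring C free) | COc1cc(OC)cc(Oc2c(OC)cc(OC)c3c2Oc2c(O)cc(O)cc2O3)c1 | intermediate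
9 | 2-bromo-6-(3,5-dimethoxyphenoxy)-3,5-dimethoxyphenol | COc1cc(OC)c(Oc2cc(OC)cc(OC)c2)c(O)c1Br | intermediate
10 | 2-(3,5-dimethoxyphenoxy)-3,5-dimethoxyphenol | COc1cc(O)c(Oc2cc(OC)cc(OC)c2)c(OC)c1 | intermediate
11 | 9-[3-(3,5-dimethoxyphenoxy)-2-hydroxy-4,6-dimethoxyphenyl]-4-(3,5-dimethoxyphenoxy)-1,3-dimethoxydibenzo[b,e][1,4]dioxine-6,8-diol (racemic about the biaryl axis) | COc1cc(OC)cc(Oc2c(OC)cc(OC)c3c2Oc2c(O)cc(O)c(-c4c(O)c(Oc5cc(OC)cc(OC)c5)c(OC)cc4OC)c2O3)c1 | intermediate (not isolated)
12 | octa-O-methylphlorofucofuroeckol A (only the ring C hydroxyl free) | COc1cc(OC)cc(Oc2c(OC)cc(OC)c3c2Oc2c(O)cc4oc5c(Oc6cc(OC)cc(OC)c6)c(OC)cc(OC)c5c4c2O3)c1 | intermediate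
13 | phlorofucofuroeckol A (achiral) | Oc1cc(O)cc(Oc2c(O)cc(O)c3c2Oc2c(O)cc4oc5c(Oc6cc(O)cc(O)c6)c(O)cc(O)c5c4c2O3)c1 | target

Total steps: 9. Longest linear sequence: 7 (steps 1, 2, 3, 4, 5, 8, 9).

Steps most likely to fail

**Step 8.**
- Risk: homo-coupling of 8, attack at C7 instead of C9, attack through C4 of 10 (para to its OH), or a second arylation would each cut the yield. The acid stage could also open the dioxin at C9a.
- Fallback: fix both bonding carbons with pre-installed groups. It sets out from 8 and 4 and comes back to the route at 11.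
- NBS (1 equiv, THF, −78 °C) brominates the free resorcinol ring of 8 para to the 6-OH. This gives 9-bromo-4-(3,5-dimethoxyphenoxy)-1,3-dimethoxydibenzo[b,e][1,4]dioxine-6,8-diol F1.
- Bromide 4 already carries its bromine on the carbon that has to bond. It is borylated (B2pin2, Pd(OAc)2, SPhos, KOAc, dioxane, 100 °C) to 2-[3-(3,5-dimethoxyphenoxy)-2,4,6-trimethoxyphenyl]-4,4,5,5-tetramethyl-1,3,2-dioxaborolane F2.
- Suzuki–Miyaura coupling of the two (Pd(OAc)2, SPhos, K3PO4, toluene/H2O, 100 °C) gives 9-[3-(3,5-dimethoxyphenoxy)-2,4,6-trimethoxyphenyl]-4-(3,5-dimethoxyphenoxy)-1,3-dimethoxydibenzo[b,e][1,4]dioxine-6,8-diol F3.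
- BCl3 (CH2Cl2, 0 °C) then cleaves the one methoxy group flanked by the new aryl group and the ring E ether. This gives 11, which is closed to 12 with HCl as in the second stage of step 8.

**Step 5.**
- Risk: product 8 is at least as easy to oxidise as 7, so over-oxidation and bieckol-type dimers compete. Radical addition to the arene may also simply be too slow.
- Fallback: replace the C–H/O–H oxidation by halogenation and substitution. It sets out from 7 and comes back at 8.
- NBS (1 equiv, THF, −78 °C) brominates the most activated ring, the free resorcinol ring C, para to one OH and next to the ether oxygen. This gives 2-(2-bromo-3,5-dihydroxyphenoxy)-6-(3,5-dimethoxyphenoxy)-3,5-dimethoxyphenol F4.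
- An intramolecular Ullmann etherification (CuI, picolinic acid, K3PO4, DMSO, 80 °C) lets the ring B phenoxide displace the bromide and gives 8.

**Step 3.**
- Risk: the bromide of 4 is very electron-rich and flanked by two methoxy groups, so slow coupling and hydrodebromination are likely.
- Fallback: invert the polarity of the ether synthesis. It sets out from 4 and comes back at 6.
- Palladium-catalysed hydroxylation (Pd2(dba)3, t-BuXPhos, KOH, dioxane/H2O, 100 °C) turns 4 into 3-(3,5-dimethoxyphenoxy)-2,4,6-trimethoxyphenol F5.
- This hindered phenol is then coupled with the unhindered, commercial 1-bromo-3,5-bis(benzyloxy)benzene (CuI, picolinic acid, K3PO4, DMSO, 100 °C) to give 6.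

Further compounds
F1 | step 8 | 9-bromo-4-(3,5-dimethoxyphenoxy)-1,3-dimethoxydibenzo[b,e][1,4]dioxine-6,8-diol | COc1cc(OC)cc(Oc2c(OC)cc(OC)c3c2Oc2c(O)cc(O)c(Br)c2O3)c1
F2 | step 8 | 2-[3-(3,5-dimethoxyphenoxy)-2,4,6-trimethoxyphenyl]-4,4,5,5-tetramethyl-1,3,2-dioxaborolane | COc1cc(OC)c(Oc2cc(OC)cc(OC)c2)c(OC)c1B1OC(C)(C)C(C)(C)O1
F3 | step 8 | 9-[3-(3,5-dimethoxyphenoxy)-2,4,6-trimethoxyphenyl]-4-(3,5-dimethoxyphenoxy)-1,3-dimethoxydibenzo[b,e][1,4]dioxine-6,8-diol | COc1cc(OC)cc(Oc2c(OC)cc(OC)c3c2Oc2c(O)cc(O)c(-c4c(OC)c(Oc5cc(OC)cc(OC)c5)c(OC)cc4OC)c2O3)c1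
F4 | step 5 | 2-(2-bromo-3,5-dihydroxyphenoxy)-6-(3,5-dimethoxyphenoxy)-3,5-dimethoxyphenol | COc1cc(OC)c(Oc2cc(OC)cc(OC)c2)c(O)c1Oc1cc(O)cc(O)c1Br
F5 | step 3 | 3-(3,5-dimethoxyphenoxy)-2,4,6-trimethoxyphenol | COc1cc(OC)c(Oc2cc(OC)cc(OC)c2)c(OC)c1O
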